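Remark on the chemistry: the target has no stereocentre, so the chiral compounds of the route (6, 11, 12) are carried as racemates. Ring A is numbered from the carbonyl-bearing carbon (C1; OH at C2, OMe at C4, chain at C5), and the chain carbons are called α (on ring A), β and γ (on ring C).

## Structural features

The target is a 2-hydroxy-4-methoxybenzophenone. Ring A is a 1,2,4,5-tetrasubstituted benzene joined through the ketone carbon at C1 to ring B, a 4-hydroxyphenyl group. Ring A also carries a chelated hydroxyl at C2, a methoxy group at C4 and, at C5, a saturated chain Cα–Cβ–Cγ that ends in ring C, a second 4-hydroxyphenyl group. There are no rings other than the three benzene rings and no stereocentre; the only stereocentres in the route are the two directly bonded cyclopropane carbons Cα and Cγ of 11 and 12, and both are erased again. The fragile groups are the diaryl ketone, which is reducible on palladium, and the three phenols, which make all rings electron-rich and sensitive to oxidants and electrophiles. The difficulty is regiochemical and chemoselective: four different substituents must sit in the right order on ring A, only one of four oxygen atoms is methylated, and an unfunctionalised three-carbon link must be made between two arenes without harming the ketone. The substitution pattern of ring A maps onto 2-hydroxy-4-methoxybenzaldehyde, whose C5 position (para to OH, ortho to OMe) is its most nucleophilic site. The key step uses the fact that Cα and Cγ are both benzylic: the chain equals an alkene between ring A C5 and ring C plus one CH2 (Cβ). Methylene transfer to that alkene gives a 1,2-diarylcyclopropane whose Cα–Cγ bond, flanked by rings A and C, is the one that hydrogenolysis breaks.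

## Logic of the disconnections

13 to 11: in the backward sense no skeletal bond is cut. A bond is added between Cα and Cγ, and the three phenolic O–H bonds are replaced by O–CH2Ph bonds. This is chosen because the Cα–Cγ bond lies between two arenes and is therefore the ring bond a palladium catalyst cleaves, under the same conditions that remove benzyl ethers. The gain is that the inert propane chain becomes the product of a cyclopropanation and the whole deprotection is folded into the same operation. The demand on the forward step is that hydrogen cleaves only the diaryl-flanked ring bond and the benzyl ethers (passing through 12) and is stopped before the ketone is reduced.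

11 to 10: the Cα–Cβ and Cβ–Cγ bonds are cut, which removes the CH2 group, the three-membered ring and both stereocentres. The cut is placed there because both bonds belong to a cyclopropane and can be made together by a [2+1] methylene transfer. The gain is an (E)-1,2-diaryl alkene that cross-coupling can assemble. The forward step needs a carbenoid electrophilic enough for a 1,2-diaryl alkene, stereospecific transfer, and no reaction at the ketone.

10 to 7 and 9: the sp2–sp2 bond between ring A C5 and Cα is cut. This splits the molecule into two fragments of similar size and puts the halogen of 7 on the carbon that electrophilic substitution reaches most easily. The forward step must give the linear E alkene from an electron-rich aryl bromide.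

9 to 8: the Cγ=Cα double bond is cut to a purchasable aldehyde and a one-carbon ylide. The demand is only a clean methylenation.

7 to 6, and 6 to 3 and 4 (through 5): the oxidation level at the carbinol carbon is adjusted, then the bond between that carbon and ring B is cut. The carbonyl carbon is thus already present in the ring A aldehyde and ring B enters as a nucleophile. The forward addition must be faster than any exchange at the C–Br bond of 3, and the oxidation must spare benzyl ethers.

3 to 2, and 2 to 1: the O–CH2Ph bond and then the C5–Br bond are cut, which leads to a commercial aldehyde that holds the C1, C2 and C4 substituents. The forward bromination must go only to C5 and only once.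

## Other disconnections considered

Alternative 1: The cut goes through ring A itself. The C1–C2 bond (aroyl-bearing to hydroxyl-bearing carbon) and the C5–C6 bond (chain-bearing carbon to the C6–H carbon) are broken. This leaves the oxygenated diene 1,3-dimethoxy-1-(trimethylsilyloxy)-7-[4-(tert-butyldimethylsilyloxy)phenyl]hepta-1,3-diene A2 and the ynone 1-[4-(tert-butyldimethylsilyloxy)phenyl]prop-2-yn-1-one A3.
- Forward key step: a regioselective Diels–Alder reaction (nucleophilic C4 terminus of A2 to the β-carbon of A3, ketene acetal carbon to the α-carbon), then loss of methanol and of the trimethylsilyl group, would aromatise the adduct to the bis-silyl ether A1. Fluoride would then give 13.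
- In its favour: the polarity of the two partners fixes all four substituents of ring A. The C2 hydroxyl is born free, the C4 methoxy is already present, and the chain enters as an ordinary saturated alkyl group.
- Better than the chosen plan on one point: no reduction is ever run with the ketone present, whereas the final hydrogenolysis of the chosen plan has to spare the carbonyl.
- Against it: A2 needs about five operations (a 3-arylpropyl halide, an acetoacetate dianion, enol ether and silyl ketene acetal formation). It is hydrolytically labile and forms as a mixture of geometric isomers, whose reactivity drops once C4 carries a substituent. A3 is a reactive conjugate acceptor prone to polymerisation. Aromatisation competes with plain hydrolysis of the adduct to a cyclohexenone.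
- Comparison: structurally both plans join three fragments. Mechanistically the alternative rests on a pericyclic step with a diene that cannot be stored, while the chosen plan uses shelf-stable arenes and two steps of wide scope. In step count the two are about equal (roughly nine operations against eight), so the choice rests on robustness.

Alternative 2: Ring B is dismantled. Two of its C–C bonds are cut, so that three ring carbons come from dimethyl 3-oxopentanedioate A6 and the other three, with the ketone carbon and ring A, from 6-{3-[4-(benzyloxy)phenyl]propyl}-7-methoxy-4-oxo-4H-chromene-3-carbaldehyde A5.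
- Forward key step: base-mediated conjugate addition of A6 to C2 of A5, opening of the pyranone to free the ring A phenoxide, and intramolecular Knoevenagel condensation on the formyl group followed by enolisation would give the benzophenone A4. In A4 ring B carries its hydroxyl between two ester groups.
- In its favour: the ketone and the chelated ortho hydroxyl of ring A come directly from C4 and O1 of the chromone, so no regiocontrol, organometallic addition or oxidation is needed. The domino step is metal-free.
- Better than the chosen plan on one point: the chain would already be saturated, so the only reduction left is the cleavage of one benzyl ether, which is gentler toward the ketone than a ring hydrogenolysis.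
- Against it: the real problem, the Cα–Cβ–Cγ link at C5, is not addressed and would have to be solved earlier on an acetophenone by some other C–C bond formation. A5 needs that acetophenone plus a formylation–cyclisation. A4 carries two superfluous esters, whose removal needs saponification and a twofold decarboxylation under forcing thermal conditions.
- Comparison: the key step is spent on the easiest ring, a plain 4-hydroxyphenyl group that is built atom by atom and then trimmed. The mechanism is attractive but the fit to the structure is poor, and the route is estimated to be four or more operations longer.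

Alternative 3: The cut is at the Cα–Cβ bond, with a temporary bond from the C4 oxygen of ring A to Cγ. Backwards, the methyl of the C4 methoxy group is removed and the phenol oxygen is tied to Cγ as the 2-arylchroman A7. A7 is then split into the ortho-quinone methide A10 and 4-(triisopropylsilyloxy)styrene A9.
- Forward key step: heating the salicyl alcohol A8 would expel water to give A10. As an electron-poor heterodiene, A10 would add the electron-rich styrene A9 in an inverse-demand [4+2] cycloaddition, with oxygen bonding to the benzylic carbon. Reductive cleavage of the benzylic O–Cγ bond of A7, methylation of the freed C4 phenol and removal of the benzyl and silyl groups would then lead to 13.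
- In its favour: the step is convergent and metal-free. It forms the Cα–Cβ bond and brings in ring C with the whole chain at once, and its regiochemistry follows from the polarisation of both partners.
- Equal to the chosen plan on two points: it creates a stereocentre that is later erased, so stereochemical economy is the same, and its convergence is at least equal to that of the Heck coupling.
- Against it: the C4 oxygen must be a free phenol during the key step, so the methyl group has to go on afterwards in the presence of three other masked hydroxyls. Opening the flavan is a benzylic C–O hydrogenolysis that endangers the diaryl ketone at least as much as the cyclopropane opening does. A10 tends to dimerise and A9 to polymerise at the temperature needed. A8 needs its own regioselective hydroxymethylation of a differentially protected 2,4-dihydroxybenzophenone.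
- Comparison: three to four operations follow its key step, against one in the chosen plan, so it loses on step economy.

Key step: step 7

## Route

Step 1
Reactants: 1 2-hydroxy-4-methoxybenzaldehyde
Product: 2 5-bromo-2-hydroxy-4-methoxybenzaldehyde
Conditions: Br2 (1.05 equiv), AcOH, rt
Reagents that add atoms: bromine, BrBr
Why: Electrophilic aromatic bromination; C5 is para to the hydroxyl, ortho to the methoxy group and meta to the formyl group, while the other activated site, C3, is flanked by two substituents, so monobromination should take place at C5.

Step 2
Reactants: 2 5-bromo-2-hydroxy-4-methoxybenzaldehyde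
Product: 3 2-(benzyloxy)-5-bromo-4-methoxybenzaldehyde
Conditions: BnBr, K2CO3, DMF, 50 °C
Reagents that add atoms: benzyl bromide, BrCc1ccccc1
Why: Williamson ether synthesis (SN2 of the phenoxide on benzyl bromide); the benzyl ether masks the acidic phenol for the Grignard, Heck and zinc carbenoid steps and is removed in the final hydrogenolysis without an extra step.

Step 3
Reactants: 3 2-(benzyloxy)-5-bromo-4-methoxybenzaldehyde; 4 1-(benzyloxy)-4-bromobenzene
Product: 6 rac-[2-(benzyloxy)-5-bromo-4-methoxyphenyl][4-(benzyloxy)phenyl]methanol, via aryl Grignard reagent 5 (not isolated)
Conditions: 4, Mg, I2 (cat.), THF, reflux; then 3, THF, 0 °C to rt; sat. aq. NH4Cl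
Reagents that add atoms: none
Why: Grignard formation and 1,2-addition to the aldehyde; carbonyl addition at 0 °C is far faster than bromine–magnesium exchange at the electron-rich C–Br bond of 3, and the new carbinol centre is racemic and is removed by oxidation in step 4.

Step 4
Reactants: 6 rac-[2-(benzyloxy)-5-bromo-4-methoxyphenyl][4-(benzyloxy)phenyl]methanol
Product: 7 [2-(benzyloxy)-5-bromo-4-methoxyphenyl][4-(benzyloxy)phenyl]methanone
Conditions: activated MnO2 (excess), CH2Cl2, rt
Reagents that add atoms: none
Why: MnO2 oxidation of a doubly benzylic, electron-rich carbinol to the diaryl ketone; benzyl ethers, the aryl bromide and the methyl ether are inert to this reagent.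

Step 5
Reactants: 8 4-(benzyloxy)benzaldehyde
Product: 9 1-(benzyloxy)-4-ethenylbenzene
Conditions: Ph3PCH3Br, KOtBu, THF, 0 °C to rt
Reagents that add atoms: methyltriphenylphosphonium bromide, C[P+](c1ccccc1)(c1ccccc1)c1ccccc1.[Br-]
Why: Wittig methylenation of a non-enolisable aromatic aldehyde with the unstabilised ylide; no geometry issue arises for a terminal alkene.

Step 6
Reactants: 7 [2-(benzyloxy)-5-bromo-4-methoxyphenyl][4-(benzyloxy)phenyl]methanone; 9 1-(benzyloxy)-4-ethenylbenzene
Product: 10 {2-(benzyloxy)-5-[(E)-2-(4-benzyloxyphenyl)ethenyl]-4-methoxyphenyl}[4-(benzyloxy)phenyl]methanone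
Conditions: Pd(OAc)2 (5 mol %), P(o-tolyl)3 (12 mol %), Et3N, DMF, 100 °C
Reagents that add atoms: none
Why: Mizoroki–Heck reaction; zerovalent palladium inserts into the C–Br bond, the styrene inserts syn with the aryl group going to its terminal carbon, and syn β-hydride elimination from the less strained rotamer should give the (E)-alkene, while the ketone and the ethers are not involved.

Step 7
Reactants: 10 {2-(benzyloxy)-5-[(E)-2-(4-benzyloxyphenyl)ethenyl]-4-methoxyphenyl}[4-(benzyloxy)phenyl]methanone
Product: 11 rac-{2-(benzyloxy)-5-[(1R,2R)-2-(4-benzyloxyphenyl)cyclopropyl]-4-methoxyphenyl}[4-(benzyloxy)phenyl]methanone (trans)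
Conditions: Et2Zn, CF3CO2H, CH2I2 (2.5 equiv each), CH2Cl2, 0 °C; then 10, 0 °C to rt; aq. NH4Cl
Reagents that add atoms: diiodomethane, ICI
Why: Simmons–Smith-type cyclopropanation with the trifluoroacetate-modified zinc carbenoid: protonolysis of one Zn–Et bond by CF3CO2H and iodine–zinc exchange with CH2I2 give CF3CO2ZnCH2I, whose electron-poor carboxylate ligand makes the carbenoid carbon electrophilic enough for a 1,2-diaryl alkene. The CH2 group is delivered to the C=C bond of 10 through a concerted, asynchronous three-centre (butterfly) transition state in which Cα–Cβ and Cβ–Cγ form together while iodide passes to zinc; the closest known reaction type is the cyclopropanation of (E)-stilbene and other unfunctionalised aryl alkenes with this reagent. The three-membered ring is closed intermolecularly by this single [2+1] transfer, so no cationic or radical intermediate exists in which the former double bond could rotate. The two new stereocentres, Cα and Cγ, are set relative to each other by the E geometry of the alkene, which is carried over stereospecifically into the trans ring; neither face is favoured and none needs to be, so 11 should be racemic, and both centres vanish in step 8. The step needs chemoselectivity for the alkene over the ketone, the benzyl ethers and the arenes: the alkene is the most nucleophilic π bond, being conjugated with the para benzyloxy group of ring C and with the ortho methoxy and para benzyloxy groups of ring A, whereas the ketone is meta to it, is not conjugated with it, and a diaryl ketone is neither alkylated by zinc alkyls nor methylenated by zinc carbenoids without an added promoter. A short reaction time and a mild NH4Cl quench limit Lewis acid opening of the donor-substituted cyclopropane by the zinc iodide salts.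

Step 8
Reactants: 11 rac-{2-(benzyloxy)-5-[(1R,2R)-2-(4-benzyloxyphenyl)cyclopropyl]-4-methoxyphenyl}[4-(benzyloxy)phenyl]methanone (trans)
Product: 13 {2-hydroxy-5-[3-(4-hydroxyphenyl)propyl]-4-methoxyphenyl}(4-hydroxyphenyl)methanone (target), via debenzylated trans-cyclopropane 12 (not isolated)
Conditions: H2 (1 atm), 10% Pd/C, EtOAc, rt; stopped when 12 is consumed
Reagents that add atoms: none
Why: Heterogeneous hydrogenolysis; the three benzyl aryl ethers should cleave first, then the Cα–Cγ ring bond, the weakest one because both carbons are benzylic, adds hydrogen on palladium and turns both stereocentres into CH2 groups, while the neutral aprotic medium and the electron-rich, chelated 2-hydroxybenzophenone slow carbonyl reduction.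

## Compound list

1 | 2-hydroxy-4-methoxybenzaldehyde | COc1ccc(C=O)c(O)c1 | starting material
2 | 5-bromo-2-hydroxy-4-methoxybenzaldehyde | COc1cc(O)c(C=O)cc1Br | intermediate
3 | 2-(benzyloxy)-5-bromo-4-methoxybenzaldehyde | COc1cc(OCc2ccccc2)c(C=O)cc1Br | intermediate
4 | 1-(benzyloxy)-4-bromobenzene | Brc1ccc(OCc2ccccc2)cc1 | starting material
5 | [4-(benzyloxy)phenyl]magnesium bromide | Br[Mg]c1ccc(OCc2ccccc2)cc1 | intermediate (not isolated)
6 | rac-[2-(benzyloxy)-5-bromo-4-methoxyphenyl][4-(benzyloxy)phenyl]methanol | COc1cc(OCc2ccccc2)c(C(O)c2ccc(OCc3ccccc3)cc2)cc1Br | intermediate
7 | [2-(benzyloxy)-5-bromo-4-methoxyphenyl][4-(benzyloxy)phenyl]methanone | COc1cc(OCc2ccccc2)c(C(=O)c2ccc(OCc3ccccc3)cc2)cc1Br | intermediate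
8 | 4-(benzyloxy)benzaldehyde | O=Cc1ccc(OCc2ccccc2)cc1 | starting material
9 | 1-(benzyloxy)-4-ethenylbenzene | C=Cc1ccc(OCc2ccccc2)cc1 | intermediate
10 | {2-(benzyloxy)-5-[(E)-2-(4-benzyloxyphenyl)ethenyl]-4-methoxyphenyl}[4-(benzyloxy)phenyl]methanone | COc1cc(OCc2ccccc2)c(C(=O)c2ccc(OCc3ccccc3)cc2)cc1/C=C/c1ccc(OCc2ccccc2)cc1 | intermediate
11 | rac-{2-(benzyloxy)-5-[(1R,2R)-2-(4-benzyloxyphenyl)cyclopropyl]-4-methoxyphenyl}[4-(benzyloxy)phenyl]methanone (trans, one enantiomer drawn) | COc1cc(OCc2ccccc2)c(C(=O)c2ccc(OCc3ccccc3)cc2)cc1[C@@H]1C[C@H]1c1ccc(OCc2ccccc2)cc1 | intermediate
12 | rac-{2-hydroxy-5-[(1R,2R)-2-(4-hydroxyphenyl)cyclopropyl]-4-methoxyphenyl}(4-hydroxyphenyl)methanone (trans, one enantiomer drawn) | COc1cc(O)c(C(=O)c2ccc(O)cc2)cc1[C@@H]1C[C@H]1c1ccc(O)cc1 | intermediate (not isolated)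
13 | {2-hydroxy-5-[3-(4-hydroxyphenyl)propyl]-4-methoxyphenyl}(4-hydroxyphenyl)methanone | COc1cc(O)c(C(=O)c2ccc(O)cc2)cc1CCCc1ccc(O)cc1 | target

## Step count and risk

Total step count: 8. Longest linear sequence: 7 steps (steps 1, 2, 3, 4, 6, 7 and 8); step 5 is a one-step side branch.

Least certain steps:

Step 7 (key step). The most likely failure is incomplete methylene transfer, because the 1,2-diaryl alkene is hindered and the carbenoid decays or is tied up by the ketone and ether oxygens before it reacts. A second risk is acid-induced opening or oligomerisation of the donor-substituted cyclopropane during a long reaction. Fallback: from 10, addition of dibromocarbene (CHBr3, 50% aq. NaOH, BnEt3NCl, CH2Cl2), a free and more electrophilic carbene that also adds stereospecifically, would give rac-{2-(benzyloxy)-5-[(1R,3R)-2,2-dibromo-3-(4-benzyloxyphenyl)cyclopropyl]-4-methoxyphenyl}[4-(benzyloxy)phenyl]methanone F1. Radical chain reduction of both C–Br bonds (Bu3SnH, AIBN, toluene, 90 °C) leaves the aryl-bearing centres and the ketone alone and returns to the route at 11.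

Step 8. The most likely failure is over-reduction: the ring C–C bond opens more slowly than expected, and the carbonyl is reduced to the carbinol, or further with loss of the benzylic oxygen, before the cyclopropane is consumed. Fallback: from 11, the hydrogenation is run in EtOAc containing Et3N, which disfavours benzylic C–O hydrogenolysis, until ring opening is complete. Reduction to the carbinol level is accepted and gives 2-[hydroxy(4-hydroxyphenyl)methyl]-4-[3-(4-hydroxyphenyl)propyl]-5-methoxyphenol F2. The doubly benzylic carbinol, activated by ortho and para hydroxyl groups, is then oxidised by hydride abstraction with DDQ (1 equiv, dioxane, rt), which returns to the route at 13.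

Step 6. The most likely failure is slow oxidative addition into the electron-rich, ortho-substituted C–Br bond, with deposition of palladium metal, thermal polymerisation of 9 and some insertion with the opposite regiochemistry. Fallback: from 9, cross-metathesis with vinylboronic acid pinacol ester (second-generation Grubbs catalyst, CH2Cl2, 40 °C) would give 2-{(E)-2-[4-(benzyloxy)phenyl]ethenyl}-4,4,5,5-tetramethyl-1,3,2-dioxaborolane F3. Suzuki–Miyaura coupling of F3 with 7 (Pd(PPh3)4, K2CO3, dioxane/H2O, 90 °C) transfers the alkenyl group with retention of geometry and returns to the route at 10.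

Step 1. The most likely failure is loss of regiocontrol or over-bromination (attack at C3 or twofold bromination) on the doubly activated ring. Fallback: this one does not set out from a compound of the route but from purchased 4-bromo-3-methoxyphenol F4. Magnesium-mediated ortho-formylation (MgCl2, Et3N, paraformaldehyde, MeCN, reflux) is specific for the position ortho to the phenol and should take the unhindered one, which returns to the route at 2.

## Further compounds

F1 | step 7 | rac-{2-(benzyloxy)-5-[(1R,3R)-2,2-dibromo-3-(4-benzyloxyphenyl)cyclopropyl]-4-methoxyphenyl}[4-(benzyloxy)phenyl]methanone (trans, one enantiomer drawn) | COc1cc(OCc2ccccc2)c(C(=O)c2ccc(OCc3ccccc3)cc2)cc1[C@@H]1C(Br)(Br)[C@H]1c1ccc(OCc2ccccc2)cc1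
F2 | step 8 | 2-[hydroxy(4-hydroxyphenyl)methyl]-4-[3-(4-hydroxyphenyl)propyl]-5-methoxyphenol (racemic) | COc1cc(O)c(C(O)c2ccc(O)cc2)cc1CCCc1ccc(O)cc1
F3 | step 6 | 2-{(E)-2-[4-(benzyloxy)phenyl]ethenyl}-4,4,5,5-tetramethyl-1,3,2-dioxaborolane | CC1(C)OB(/C=C/c2ccc(OCc3ccccc3)cc2)OC1(C)C
F4 | step 1 | 4-bromo-3-methoxyphenol | COc1cc(O)ccc1Br
A1 | alternative 1 | {4-[(tert-butyldimethylsilyl)oxy]phenyl}{5-[3-(4-{[tert-butyldimethylsilyl]oxy}phenyl)propyl]-2-hydroxy-4-methoxyphenyl}methanone | COc1cc(O)c(C(=O)c2ccc(O[Si](C)(C)C(C)(C)C)cc2)cc1CCCc1ccc(O[Si](C)(C)C(C)(C)C)cc1
A2 | alternative 1 | 1,3-dimethoxy-1-(trimethylsilyloxy)-7-[4-(tert-butyldimethylsilyloxy)phenyl]hepta-1,3-diene (double bond geometry not defined) | COC(O[Si](C)(C)C)=CC(OC)=CCCCc1ccc(O[Si](C)(C)C(C)(C)C)cc1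
A3 | alternative 1 | 1-[4-(tert-butyldimethylsilyloxy)phenyl]prop-2-yn-1-one | C#CC(=O)c1ccc(O[Si](C)(C)C(C)(C)C)cc1
A4 | alternative 2 | dimethyl 5-{5-[3-(4-benzyloxyphenyl)propyl]-2-hydroxy-4-methoxybenzoyl}-2-hydroxybenzene-1,3-dicarboxylate | COC(=O)c1cc(C(=O)c2cc(CCCc3ccc(OCc4ccccc4)cc3)c(OC)cc2O)cc(C(=O)OC)c1O
A5 | alternative 2 | 6-{3-[4-(benzyloxy)phenyl]propyl}-7-methoxy-4-oxo-4H-chromene-3-carbaldehyde | COc1cc2occ(C=O)c(=O)c2cc1CCCc1ccc(OCc2ccccc2)cc1
A6 | alternative 2 | dimethyl 3-oxopentanedioate | COC(=O)CC(=O)CC(=O)OC
A7 | alternative 3 | rac-[7-(benzyloxy)-2-{4-[(triisopropylsilyl)oxy]phenyl}chroman-6-yl]{4-[(triisopropylsilyl)oxy]phenyl}methanone | O=C(c1ccc(O[Si](C(C)C)(C(C)C)C(C)C)cc1)c1cc2c(cc1OCc1ccccc1)OC(c1ccc(O[Si](C(C)C)(C(C)C)C(C)C)cc1)CC2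
A8 | alternative 3 | [2-(benzyloxy)-4-hydroxy-5-(hydroxymethyl)phenyl]{4-[(triisopropylsilyl)oxy]phenyl}methanone | OCc1cc(C(=O)c2ccc(O[Si](C(C)C)(C(C)C)C(C)C)cc2)c(OCc2ccccc2)cc1O
A9 | alternative 3 | triisopropyl(4-ethenylphenoxy)silane | C=Cc1ccc(O[Si](C(C)C)(C(C)C)C(C)C)cc1
A10 | alternative 3 | 3-(benzyloxy)-6-methylidene-4-{4-[(triisopropylsilyl)oxy]benzoyl}cyclohexa-2,4-dien-1-one | C=C1C=C(C(=O)c2ccc(O[Si](C(C)C)(C(C)C)C(C)C)cc2)C(OCc2ccccc2)=CC1=O
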